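**Strategy.** Ring A of the chromene is disconnected across C4a–C5 and C6–C7. Since ring A and the pyran ring share the C4a–C8a bond, the pyran can enter the key step already built, as a 2H,5H-pyrano[4,3-b]pyran-5-one. Its lactone diene supplies C7 (carrying the ring B phenethyl chain), C8, C8a and C4a. A silver-promoted [4+2] addition of a prenyl-bearing siloxyalkyne and loss of CO2 then deliver C5 with its oxygen and C6 with its prenyl group, and aromatise ring A in one operation, the ring oxygen being fixed beforehand. Fluoride finally frees both phenols.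

Key step: step 6

Remark: the target has no stereocentre, so no stereocontrol is needed. Dihydroresveratrol and 4-{[tert-butyl(dimethyl)silyl]oxy}benzaldehyde appear only in fallbacks and are assumed to be purchased. The ynol oxygen carries triisopropylsilyl (bulky enough for O-silylation of the ynolate), and ring B carries tert-butyldimethylsilyl, so one fluoride treatment removes both.

**Route**

Step 1
Reactants: 1 4-methylphenol
Product: 2 tert-butyldimethyl(4-methylphenoxy)silane
Conditions: TBSCl, imidazole, DMF, rt
Reagents that add atoms: tert-butyldimethylsilyl chloride, CC(C)(C)[Si](C)(C)Cl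
Why: Imidazole-promoted O-silylation of a phenol is routine and should give the aryl silyl ether cleanly.

Step 2
Reactants: 2 tert-butyldimethyl(4-methylphenoxy)silane
Product: 3 [4-(bromomethyl)phenoxy](tert-butyl)dimethylsilane
Conditions: NBS, AIBN (5 mol%), PhCF3, 90 °C; filtered and used crude
Reagents that add atoms: N-bromosuccinimide, O=C1CCC(=O)N1Br
Why: Wohl–Ziegler benzylic bromination; a non-polar solvent and a radical initiator should favour the benzylic position over the ring, and the aryl silyl ether is inert to radical conditions.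

Step 3
Reactants: 4 4-hydroxy-6-methyl-2H-pyran-2-one; 3 [4-(bromomethyl)phenoxy](tert-butyl)dimethylsilane
Product: 6 6-[2-(4-{[tert-butyl(dimethyl)silyl]oxy}phenyl)ethyl]-4-hydroxy-2H-pyran-2-one, via dilithium pyranone dianion 5 (not isolated)
Conditions: LiN(iPr)2 (2.2 equiv per 4), THF–DMPU, −78 °C; 3, −78 → −20 °C; 1 M HCl
Reagents that add atoms: none
Why: Double deprotonation of the 4-hydroxy-6-methylpyranone gives a dianion whose methyl carbanion is the most nucleophilic site, so C-alkylation by the benzylic bromide (dianion alkylation) should extend the methyl group to the arylethyl chain.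

Step 4
Reactants: 6 6-[2-(4-{[tert-butyl(dimethyl)silyl]oxy}phenyl)ethyl]-4-hydroxy-2H-pyran-2-one; 7 3-methylbut-2-enal
Product: 9 7-[2-(4-{[tert-butyl(dimethyl)silyl]oxy}phenyl)ethyl]-2,2-dimethyl-2H,5H-pyrano[4,3-b]pyran-5-one, via oxatriene 8 (not isolated)
Conditions: 7 (1.5 equiv), ethylenediammonium diacetate (10 mol%), EtOAc, 60 °C
Reagents that add atoms: none
Why: Knoevenagel condensation of the enal at pyranone C3 followed by oxa-6π electrocyclisation onto the C4 oxygen (formal [3+3] annulation of 4-hydroxy-2-pyranones with enals) should give the 2,2-dimethylpyran fused to the intact 2-pyranone.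

Step 5
Reactants: 10 ethyl 4-methylpent-3-enoate
Product: 13 triisopropyl[(5-methylhex-4-en-1-yn-1-yl)oxy]silane, via dibromoenolate 11 (not isolated), via lithium ynolate 12 (not isolated)
Conditions: CH2Br2, LiTMP (lithium 2,2,6,6-tetramethylpiperidide), THF, −78 °C; LiN(SiMe3)2; n-BuLi, −78 → 0 °C; iPr3SiCl, −78 °C → rt
Reagents that add atoms: dibromomethane, BrCBr; triisopropylsilyl chloride, CC(C)[Si](Cl)(C(C)C)C(C)C
Why: Kowalski ester homologation: dibromomethyllithium adds to the ester at −78 °C, bromine–lithium exchange on dibromoenolate 11 triggers the 1,2-shift to ynolate 12, and the bulky chlorosilane should silylate on oxygen to give the siloxyalkyne.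

Step 6
Reactants: 9 7-[2-(4-{[tert-butyl(dimethyl)silyl]oxy}phenyl)ethyl]-2,2-dimethyl-2H,5H-pyrano[4,3-b]pyran-5-one; 13 triisopropyl[(5-methylhex-4-en-1-yn-1-yl)oxy]silane
Product: 15 tert-butyl(dimethyl){4-[2-(2,2-dimethyl-6-(3-methylbut-2-en-1-yl)-5-{[tri(propan-2-yl)silyl]oxy}-2H-chromen-7-yl)ethyl]phenoxy}silane, via bridged lactone 14 (not isolated)
Conditions: AgN(SO2CF3)2 (10 mol%), 13 (2 equiv, slow addition), 4 Å MS, ClCH2CH2Cl, rt → 60 °C
Reagents that add atoms: none
Why: Proposed new method: AgN(SO2CF3)2, a monovalent silver Lewis acid, binds the lactone carbonyl of 9 (made more basic by the 4-alkoxy donor) and lowers the LUMO of the pyranone, so that the alkyne carbon of 13 remote from oxygen bonds to pyranone C6 (future C7) while the ketenium-like siloxy carbon closes onto the ketene-acetal-like pyranone C3 (future C4a), giving bridged lactone 14, which expels CO2 by retro-[4+2] and aromatises. The closest known reaction types are the Diels–Alder/CO2-extrusion benzannulation of 2-pyranones with alkynes (acceptor-substituted pyranones with ynamines or alkoxyalkynes, 4-alkoxypyranones with acetylenic esters) and the AgN(SO2CF3)2-promoted stepwise cycloadditions of siloxyalkynes with unsaturated carbonyl compounds and with azadienes that then lose N2. Ring A is closed by an intermolecular, asynchronous [4+2] cycloaddition (C6–C7 bond leading, C4a–C5 bond completing the 6-membered closure) followed by cycloreversion. No stereocentre is created in the product, the two bridgeheads of 14 becoming aromatic carbons. The step needs a single regiochemistry, siloxy carbon on pyranone C3 and prenyl-bearing carbon on pyranone C6, and this should be secured by matched polarity: the alkyne is nucleophilic only at the carbon remote from oxygen, and in the activated pyranone C6 is the electrophilic terminus (C4 is deactivated by its ether oxygen) while C3 is the nucleophilic one. Since the pyran is already in place the ring oxygen cannot end up on the wrong carbon, and the prenyl alkene, the pyran alkene and both silyl ethers should be spectators under these mild conditions.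

Step 7
Reactants: 15 tert-butyl(dimethyl){4-[2-(2,2-dimethyl-6-(3-methylbut-2-en-1-yl)-5-{[tri(propan-2-yl)silyl]oxy}-2H-chromen-7-yl)ethyl]phenoxy}silane
Product: 16 7-[2-(4-hydroxyphenyl)ethyl]-2,2-dimethyl-6-(3-methylbut-2-en-1-yl)-2H-chromen-5-ol
Conditions: Bu4NF (2.5 equiv), THF, 0 °C → rt; aq. NH4Cl
Reagents that add atoms: none
Why: Fluoride desilylation of both aryl silyl ethers should be fast because aryloxides are good leaving groups, and it leaves the chromene and prenyl alkenes untouched.

**Compound list**

1 | 4-methylphenol | Cc1ccc(O)cc1 | starting material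
2 | tert-butyldimethyl(4-methylphenoxy)silane | Cc1ccc(O[Si](C)(C)C(C)(C)C)cc1 | intermediate
3 | [4-(bromomethyl)phenoxy](tert-butyl)dimethylsilane | BrCc1ccc(O[Si](C)(C)C(C)(C)C)cc1 | intermediate
4 | 4-hydroxy-6-methyl-2H-pyran-2-one | CC1=CC(O)=CC(=O)O1 | starting material
5 | dilithium dianion of 4 (deprotonated at the 4-hydroxyl and at the 6-methyl group) | [Li+].[Li+].[CH2-]C1=CC([O-])=CC(=O)O1 | intermediate
6 | 6-[2-(4-{[tert-butyl(dimethyl)silyl]oxy}phenyl)ethyl]-4-hydroxy-2H-pyran-2-one | O=C1C=C(O)C=C(CCc2ccc(O[Si](C)(C)C(C)(C)C)cc2)O1 | intermediate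
7 | 3-methylbut-2-enal | CC(C)=CC=O | starting material
8 | 6-[2-(4-{[tert-butyl(dimethyl)silyl]oxy}phenyl)ethyl]-3-(3-methylbut-2-en-1-ylidene)-2H-pyran-2,4(3H)-dione (1-oxatriene; the isomer with the diene arm cis to the C4 carbonyl, which cyclises, is drawn) | CC(C)=C/C=C1\C(=O)C=C(CCc2ccc(O[Si](C)(C)C(C)(C)C)cc2)OC1=O | intermediate
9 | 7-[2-(4-{[tert-butyl(dimethyl)silyl]oxy}phenyl)ethyl]-2,2-dimethyl-2H,5H-pyrano[4,3-b]pyran-5-one | CC1(C)C=CC2=C(O1)C=C(CCc3ccc(O[Si](C)(C)C(C)(C)C)cc3)OC2=O | intermediate
10 | ethyl 4-methylpent-3-enoate | CCOC(=O)CC=C(C)C | starting material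
11 | lithium 1,1-dibromo-5-methylhexa-1,4-dien-2-olate | [Li+].[O-]C(CC=C(C)C)=C(Br)Br | intermediate
12 | lithium 5-methylhex-4-en-1-yn-1-olate | [Li+].[O-]C#CCC=C(C)C | intermediate
13 | triisopropyl[(5-methylhex-4-en-1-yn-1-yl)oxy]silane | CC(C)=CCC#CO[Si](C(C)C)(C(C)C)C(C)C | intermediate
14 | bridged lactone (racemic, bridgehead configuration fixed by the bicycle): 2-oxabicyclo[2.2.2]octa-5,7-dien-3-one with the lactone bridge between former pyranone C3 and C6, the dimethylpyran fused across former C3–C4, the arylethyl chain on the C6 bridgehead, and the new alkene carrying triisopropylsilyloxy next to former C3 and prenyl next to former C6 | O=C1OC2(CCc3ccc(O[Si](C)(C)C(C)(C)C)cc3)C=C3OC(C)(C)C=CC13C(O[Si](C(C)C)(C(C)C)C(C)C)=C2CC=C(C)C | intermediate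
15 | tert-butyl(dimethyl){4-[2-(2,2-dimethyl-6-(3-methylbut-2-en-1-yl)-5-{[tri(propan-2-yl)silyl]oxy}-2H-chromen-7-yl)ethyl]phenoxy}silane | CC(C)=CCc1c(CCc2ccc(O[Si](C)(C)C(C)(C)C)cc2)cc2c(c1O[Si](C(C)C)(C(C)C)C(C)C)C=CC(C)(C)O2 | intermediate
16 | 7-[2-(4-hydroxyphenyl)ethyl]-2,2-dimethyl-6-(3-methylbut-2-en-1-yl)-2H-chromen-5-ol | CC(C)=CCc1c(CCc2ccc(O)cc2)cc2c(c1O)C=CC(C)(C)O2 | target

**Step count**

Total steps: 7. Longest linear sequence: 6 steps (steps 1, 2, 3, 4, 6 and 7); step 5 supplies the second fragment.

**Steps most likely to fail**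

Step 6. Both partners are electron-rich, so the cycloaddition may not start. The silver salt may instead trigger oligomerisation or hydration of the siloxyalkyne, closure may occur in a [2+2] sense on a pyranone double bond, or the 2H-pyran may open on heating. The fallback abandons the pyranone benzannulation for a resorcinol route built on known chemistry. It sets out from 3-methylbut-2-enal 7 and purchased dihydroresveratrol, 5-[2-(4-hydroxyphenyl)ethyl]benzene-1,3-diol. Ethylenediammonium diacetate in refluxing toluene should condense them at the carbon between the two ring A hydroxyls (Knoevenagel-type condensation, then oxa-6π closure) to give 7-[2-(4-hydroxyphenyl)ethyl]-2,2-dimethyl-2H-chromen-5-ol F1. The ring A phenol is the more acidic one; its sodium phenoxide (NaH, 1 equiv, toluene) should be C-prenylated by 1-bromo-3-methylbut-2-ene at C6, its only free ortho position. This rejoins the route at target 16, at the price of lower regioselectivity.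

Step 5. The carbenoid base may enolise the doubly activated CH2 of the β,γ-unsaturated ester instead of adding to its carbonyl, with migration of the alkene into conjugation; silylation on carbon is a further risk. The fallback sets out from ester 10 and reaches the ynolate by oxidation of an acetylide instead of by rearrangement. Reduction with iBu2AlH in CH2Cl2 at −78 °C should give 4-methylpent-3-enal F2. Dibromo-olefination with CBr4 and PPh3 should give 1,1-dibromo-5-methylhexa-1,4-diene F3. Treatment with n-BuLi (2 equiv, THF, −78 °C) should give (5-methylhex-4-en-1-yn-1-yl)lithium F4 in the flask (Corey–Fuchs sequence). Oxidation of F4 with lithium tert-butyl peroxide should deliver lithium ynolate 12, and silylation with iPr3SiOSO2CF3 rejoins the route at 13.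

Step 3. Proton exchange between the product anion and unreacted dianion may lead to double alkylation. O-alkylation and decomposition of the labile benzylic bromide may further erode the step. The fallback replaces alkylation by aldol addition and deoxygenation. It sets out from pyranone 4 through its dianion 5, which should add to purchased 4-{[tert-butyl(dimethyl)silyl]oxy}benzaldehyde at the methyl carbon to give 6-[2-(4-{[tert-butyl(dimethyl)silyl]oxy}phenyl)-2-hydroxyethyl]-4-hydroxy-2H-pyran-2-one F5 (racemic). Ionic hydrogenation of the benzylic alcohol (Et3SiH, CF3CO2H, CH2Cl2, 0 °C), assisted by the para silyloxy group, should then give 6, where the route is rejoined.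

**Further compounds**

F1 | step 6 | 7-[2-(4-hydroxyphenyl)ethyl]-2,2-dimethyl-2H-chromen-5-ol | CC1(C)C=Cc2c(O)cc(CCc3ccc(O)cc3)cc2O1
F2 | step 5 | 4-methylpent-3-enal | CC(C)=CCC=O
F3 | step 5 | 1,1-dibromo-5-methylhexa-1,4-diene | CC(C)=CCC=C(Br)Br
F4 | step 5 | (5-methylhex-4-en-1-yn-1-yl)lithium | [Li]C#CCC=C(C)C
F5 | step 3 | 6-[2-(4-{[tert-butyl(dimethyl)silyl]oxy}phenyl)-2-hydroxyethyl]-4-hydroxy-2H-pyran-2-one (racemic) | O=C1C=C(O)C=C(CC(O)c2ccc(O[Si](C)(C)C(C)(C)C)cc2)O1
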